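**Retrosynthetic overview**
1. The target acid comes from its methyl ester by saponification. No ring is formed in the route: the furan ring is bought as furan-3-ylmethanol and carried through.
2. The ester is cut at the bond between the stereocentre (C3 of the pentadecatrienyl side chain) and the neighbouring CH2 (C2 of that chain). This gives an 11-carbon (2Z)-2-vinyl enoate and a 19-carbon linear tetraenyl chloride, joined by a one-pot hydroboration and copper-catalysed enantioselective SN2′ allyl–alkyl coupling.
3. Enabling feature: the stereocentre is the allylic CH of a CH–C(CH3)=CH2 unit, so it is the γ-carbon of an achiral (E)-2-methylalk-2-enyl chloride whose CH2Cl becomes the =CH2. Its CH2–CH2 link to the acrylate α-carbon is the hydroborated vinyl group of a 2-vinyl acrylate. The furan ring and the other four C=C bonds are bystanders.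
4. The vinyl enoate comes from methyl 5-(furan-3-yl)pent-2-ynoate: syn-hydrostannation fixes the (Z)-acrylate and a Stille vinylation follows. The ynoate comes from 3-(bromomethyl)furan, 1,3-dilithiopropyne and ClCO2Me.
5. The chloride comes from a nerol-derived enyne (9Z; neryl bromide and lithiated 1-(trimethylsilyl)propyne, then desilylation), by carboalumination (5E) and palladium-catalysed allylation with a five-carbon allylic acetate (2E, from SeO2 oxidation of prenyl acetate).

Key step: step 12

Remark on the chemistry: the enantiomer of DTBM-SEGPHOS that delivers the alkyl group to the Re face of the allylic chloride is the one used in the key step. The sense of induction should be confirmed on a model chloride.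

**Route**

Step 1
Reactants: 1 nerol
Product: 2 neryl bromide
Conditions: PBr3 (0.4 equiv), Et2O, −10 °C to 0 °C
Reagents that add atoms: phosphorus tribromide BrP(Br)Br
Why: Bromination of a primary allylic alcohol with PBr3 (SN2 on the phosphite ester) at low temperature should proceed without allylic shift and keep the (2Z) geometry.

Step 2
Reactants: 2 neryl bromide; 3 1-(trimethylsilyl)propyne
Product: 6 (5Z)-6,10-dimethylundeca-5,9-dien-1-yne, via lithiated silylpropyne 4 (not isolated), via silylated enyne 5 (not isolated)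
Conditions: 3 (1.2 equiv), n-BuLi (1.1 equiv), THF, −78 °C to −20 °C; then 2, −78 °C to 0 °C; then MeOH, K2CO3, rt
Reagents that add atoms: none
Why: Propargylation with lithiated 1-(trimethylsilyl)propyne, which alkylates the primary allylic bromide by SN2 at its propargylic carbon (the silyl group blocks the alkyne terminus and disfavours allenyl products), followed in the same flask by carbonate-catalysed methanolysis of the C(sp)–Si bond, should give the terminal 1,5-enyne with the (Z)-alkene untouched.

Step 3
Reactants: 7 prenyl acetate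
Product: 8 (2E)-4-hydroxy-3-methylbut-2-en-1-yl acetate
Conditions: SeO2 (cat.), t-BuOOH, salicylic acid (cat.), CH2Cl2, rt
Reagents that add atoms: tert-butyl hydroperoxide CC(C)(C)OO (oxygen relayed by catalytic selenium dioxide O=[Se]=O)
Why: Selenium dioxide allylic oxidation (ene reaction, then [2,3]-sigmatropic shift) is selective for the (E)-methyl group of a trisubstituted alkene and should give the (E)-allylic alcohol.

Step 4
Reactants: 8 (2E)-4-hydroxy-3-methylbut-2-en-1-yl acetate
Product: 9 (2E)-4-[(tert-butyldimethylsilyl)oxy]-3-methylbut-2-en-1-yl acetate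
Conditions: TBSCl, imidazole, CH2Cl2, 0 °C to rt
Reagents that add atoms: tert-butyldimethylsilyl chloride CC(C)(C)[Si](C)(C)Cl
Why: Imidazole-assisted silylation of the primary alcohol protects the future chloride carbon, while the acetate stays as the leaving group for step 5.

Step 5
Reactants: 6 (5Z)-6,10-dimethylundeca-5,9-dien-1-yne; 9 (2E)-4-[(tert-butyldimethylsilyl)oxy]-3-methylbut-2-en-1-yl acetate
Product: 11 tert-butyl(dimethyl){[(2E,5E,9Z)-2,6,10,14-tetramethylpentadeca-2,5,9,13-tetraen-1-yl]oxy}silane, via alkenylalane 10 (not isolated)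
Conditions: 6, Me3Al, Cp2ZrCl2 (25 mol %), CH2Cl2, rt; then 9, Pd(PPh3)4 (5 mol %), THF, rt
Reagents that add atoms: trimethylaluminium C[Al](C)C
Why: Negishi carboalumination adds methyl and aluminium syn across the terminal alkyne (methyl to the internal carbon), which fixes the (5E) alkene, and zerovalent-palladium-catalysed allyl–alkenyl cross-coupling of the alkenylalane at the less hindered CH2 terminus of the allyl unit should give the skipped diene with both alkene geometries retained.

Step 6
Reactants: 11 tert-butyl(dimethyl){[(2E,5E,9Z)-2,6,10,14-tetramethylpentadeca-2,5,9,13-tetraen-1-yl]oxy}silane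
Product: 12 (2E,5E,9Z)-2,6,10,14-tetramethylpentadeca-2,5,9,13-tetraen-1-ol
Conditions: TBAF, THF, 0 °C
Reagents that add atoms: none
Why: Fluoride-induced desilylation cleaves only the Si–O bond and leaves the skipped tetraene untouched.

Step 7
Reactants: 12 (2E,5E,9Z)-2,6,10,14-tetramethylpentadeca-2,5,9,13-tetraen-1-ol
Product: 13 (2E,5E,9Z)-1-chloro-2,6,10,14-tetramethylpentadeca-2,5,9,13-tetraene
Conditions: PPh3, CCl4, 60 °C
Reagents that add atoms: carbon tetrachloride ClC(Cl)(Cl)Cl
Why: Appel chlorination (SN2 displacement of the alkoxyphosphonium group by chloride) under neutral conditions should convert the primary allylic alcohol into the chloride without allylic shift or change of geometry.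

Step 8
Reactants: 14 furan-3-ylmethanol
Product: 15 3-(bromomethyl)furan
Conditions: PBr3 (0.4 equiv), pyridine (cat.), Et2O, 0 °C; ether solution used at once
Reagents that add atoms: phosphorus tribromide BrP(Br)Br
Why: Bromination of the furylmethyl alcohol with PBr3 (SN2 on the phosphite ester) is fast at 0 °C, and the labile bromide is not stored.

Step 9
Reactants: 15 3-(bromomethyl)furan; 16 propargyl bromide
Product: 19 methyl 5-(furan-3-yl)pent-2-ynoate, via 1,3-dilithiopropyne 17 (not isolated), via lithium acetylide 18 (not isolated)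
Conditions: 16, n-BuLi (2 equiv), TMEDA, Et2O/hexane, −78 °C; then 15, −78 °C to 0 °C; then ClCO2Me, −78 °C to rt
Reagents that add atoms: methyl chloroformate COC(=O)Cl
Why: One-pot propargylation with 1,3-dilithiopropyne (SN2 at the furylmethyl bromide through the sp3 carbanion) followed by C-acylation of the resulting lithium acetylide with the chloroformate should give the ynoate directly.

Step 10
Reactants: 19 methyl 5-(furan-3-yl)pent-2-ynoate
Product: 20 methyl (2E)-5-(furan-3-yl)-2-(tributylstannyl)pent-2-enoate
Conditions: Bu3SnH, Pd(PPh3)4 (2 mol %), THF, 0 °C to rt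
Reagents that add atoms: tributyltin hydride CCCC[SnH](CCCC)CCCC
Why: Zerovalent-palladium-catalysed hydrostannation of a 2-ynoate is a syn addition that places tin on the α-carbon and hydrogen on the β-carbon, so the ester ends cis to the furylethyl chain as the target requires.

Step 11
Reactants: 20 methyl (2E)-5-(furan-3-yl)-2-(tributylstannyl)pent-2-enoate; 21 vinyl bromide
Product: 22 methyl (2Z)-2-ethenyl-5-(furan-3-yl)pent-2-enoate
Conditions: vinyl bromide (1 M in THF), Pd(PPh3)4 (5 mol %), CuI (copper iodide, 20 mol %), DMF, 40 °C, sealed tube; product kept cold and used promptly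
Reagents that add atoms: none
Why: Stille cross-coupling with copper iodide as co-catalyst transfers the α-alkenyl group from tin with retention of configuration and should give the (2Z)-2-vinyl enoate.

Step 12
Reactants: 22 methyl (2Z)-2-ethenyl-5-(furan-3-yl)pent-2-enoate; 13 (2E,5E,9Z)-1-chloro-2,6,10,14-tetramethylpentadeca-2,5,9,13-tetraene
Product: 24 methyl (2Z)-5-(furan-3-yl)-2-[(3R,5E,9Z)-6,10,14-trimethyl-3-(prop-1-en-2-yl)pentadeca-5,9,13-trien-1-yl]pent-2-enoate, via alkyl-9-BBN 23 (not isolated)
Conditions: 22 (1.5 equiv), (9-BBN-H)2, THF, 60 °C; then 13, (CuOTf)2·toluene (5 mol %), DTBM-SEGPHOS (10 mol %; ligand enantiomer chosen for the (3R) product), KOMe, 1,4-dioxane, 15 °C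
Reagents that add atoms: none
Why: 9-BBN adds B–H anti-Markovnikov to the only monosubstituted alkene of 22 (the ester-bearing trisubstituted alkene and the furan ring are inert), KOMe turns the alkylborane 23 into a borate that passes its primary alkyl group to the chiral bisphosphine copper methoxide, and the monovalent alkylcopper attacks the alkene of 13 anti to chloride (SN2′ oxidative addition) to give a γ-σ-allyl trivalent copper species that reductively eliminates before it can isomerise, so the new C–C bond forms at C3 of 13 and its C2–C1 unit becomes the isopropenyl group. The closest known reaction type is the copper/DTBM-SEGPHOS-catalysed γ-selective enantioselective allyl–alkyl coupling of alkyl-9-BBN reagents with primary allylic chlorides, and 2-methyl-substituted allylic chlorides of this kind are established substrates for copper-catalysed enantioselective SN2′ alkylation with Grignard reagents. No ring is closed. The new stereocentre is set by catalyst control: the ligand distinguishes the enantiotopic faces of the geometrically pure (E)-alkene, and delivery of the alkyl group to the Re face of C3 (C2 > C4 > H) gives the (R) configuration. The step needs γ over α regioselectivity (favoured by the soft alkylcopper, the chloride leaving group and the unhindered primary CH2Cl), chemoselectivity for the allylic chloride over the three other trisubstituted alkenes (none carries a leaving group) and over the enoate (α-branched and β-substituted, so a poor acceptor), and full consumption of B–H before 13 is added.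

Step 13
Reactants: 24 methyl (2Z)-5-(furan-3-yl)-2-[(3R,5E,9Z)-6,10,14-trimethyl-3-(prop-1-en-2-yl)pentadeca-5,9,13-trien-1-yl]pent-2-enoate
Product: 26 (2Z)-5-(furan-3-yl)-2-[(3R,5E,9Z)-6,10,14-trimethyl-3-(prop-1-en-2-yl)pentadeca-5,9,13-trien-1-yl]pent-2-enoic acid (target), via lithium carboxylate 25 (not isolated)
Conditions: LiOH·H2O, THF/MeOH/H2O, 40 °C; then 1 M HCl to pH 4, 0 °C
Reagents that add atoms: lithium hydroxide [Li+].[OH-]
Why: Saponification (acyl–oxygen cleavage by hydroxide) and mild acidification should give the acid, since the hindered (Z)-enoate is a poor Michael acceptor and the allylic stereocentre is not acidic, so geometry and configuration are kept.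

**Compound list**
1 | nerol, (2Z)-3,7-dimethylocta-2,6-dien-1-ol | OC/C=C(/C)CCC=C(C)C | starting material
2 | neryl bromide, (2Z)-1-bromo-3,7-dimethylocta-2,6-diene | BrC/C=C(/C)CCC=C(C)C | intermediate
3 | 1-(trimethylsilyl)propyne, trimethyl(prop-1-yn-1-yl)silane | CC#C[Si](C)(C)C | starting material
4 | [3-(trimethylsilyl)prop-2-yn-1-yl]lithium (lithiated silylpropyne) | [Li]CC#C[Si](C)(C)C | intermediate
5 | [(5Z)-6,10-dimethylundeca-5,9-dien-1-yn-1-yl]trimethylsilane (silylated enyne) | C[Si](C)(C)C#CCC/C=C(/C)CCC=C(C)C | intermediate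
6 | (5Z)-6,10-dimethylundeca-5,9-dien-1-yne | C#CCC/C=C(/C)CCC=C(C)C | intermediate
7 | prenyl acetate, 3-methylbut-2-en-1-yl acetate | CC(=O)OCC=C(C)C | starting material
8 | (2E)-4-hydroxy-3-methylbut-2-en-1-yl acetate | CC(=O)OC/C=C(\C)CO | intermediate
9 | (2E)-4-[(tert-butyldimethylsilyl)oxy]-3-methylbut-2-en-1-yl acetate | CC(=O)OC/C=C(\C)CO[Si](C)(C)C(C)(C)C | intermediate
10 | dimethyl[(1E,5Z)-2,6,10-trimethylundeca-1,5,9-trien-1-yl]alumane (alkenylalane) | C[Al](C)/C=C(\C)CC/C=C(/C)CCC=C(C)C | intermediate
11 | tert-butyl(dimethyl){[(2E,5E,9Z)-2,6,10,14-tetramethylpentadeca-2,5,9,13-tetraen-1-yl]oxy}silane | CC(C)(C)[Si](C)(C)OC/C(C)=C/C/C=C(\C)CC/C=C(/C)CCC=C(C)C | intermediate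
12 | (2E,5E,9Z)-2,6,10,14-tetramethylpentadeca-2,5,9,13-tetraen-1-ol | OC/C(C)=C/C/C=C(\C)CC/C=C(/C)CCC=C(C)C | intermediate
13 | (2E,5E,9Z)-1-chloro-2,6,10,14-tetramethylpentadeca-2,5,9,13-tetraene | ClC/C(C)=C/C/C=C(\C)CC/C=C(/C)CCC=C(C)C | intermediate
14 | furan-3-ylmethanol | OCc1ccoc1 | starting material
15 | 3-(bromomethyl)furan | BrCc1ccoc1 | intermediate
16 | propargyl bromide, 3-bromoprop-1-yne | C#CCBr | starting material
17 | 1,3-dilithiopropyne | [Li]CC#C[Li] | intermediate
18 | [4-(furan-3-yl)but-1-yn-1-yl]lithium (lithium acetylide) | [Li]C#CCCc1ccoc1 | intermediate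
19 | methyl 5-(furan-3-yl)pent-2-ynoate | COC(=O)C#CCCc1ccoc1 | intermediate
20 | methyl (2E)-5-(furan-3-yl)-2-(tributylstannyl)pent-2-enoate | COC(=O)/C(=C\CCc1ccoc1)[Sn](CCCC)(CCCC)CCCC | intermediate
21 | vinyl bromide, bromoethene | C=CBr | starting material
22 | methyl (2Z)-2-ethenyl-5-(furan-3-yl)pent-2-enoate | C=C/C(=C/CCc1ccoc1)C(=O)OC | intermediate
23 | methyl (2Z)-2-[2-(9-borabicyclo[3.3.1]nonan-9-yl)ethyl]-5-(furan-3-yl)pent-2-enoate (alkyl-9-BBN) | COC(=O)/C(CCB1C2CCCC1CCC2)=C\CCc1ccoc1 | intermediate
24 | methyl (2Z)-5-(furan-3-yl)-2-[(3R,5E,9Z)-6,10,14-trimethyl-3-(prop-1-en-2-yl)pentadeca-5,9,13-trien-1-yl]pent-2-enoate | C=C(C)[C@@H](C/C=C(\C)CC/C=C(/C)CCC=C(C)C)CC/C(=C/CCc1ccoc1)C(=O)OC | intermediate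
25 | lithium (2Z)-5-(furan-3-yl)-2-[(3R,5E,9Z)-6,10,14-trimethyl-3-(prop-1-en-2-yl)pentadeca-5,9,13-trien-1-yl]pent-2-enoate | C=C(C)[C@@H](C/C=C(\C)CC/C=C(/C)CCC=C(C)C)CC/C(=C/CCc1ccoc1)C(=O)[O-].[Li+] | intermediate
26 | (2Z)-5-(furan-3-yl)-2-[(3R,5E,9Z)-6,10,14-trimethyl-3-(prop-1-en-2-yl)pentadeca-5,9,13-trien-1-yl]pent-2-enoic acid | C=C(C)[C@@H](C/C=C(\C)CC/C=C(/C)CCC=C(C)C)CC/C(=C/CCc1ccoc1)C(=O)O | target

**Summary**
Total step count: 13. Longest linear sequence: 7 steps (steps 1, 2, 5, 6, 7, 12, 13).

**Steps most likely to fail**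

Step 12. The chiral copper catalyst may discriminate the alkene faces poorly, because the methyl group on the central allyl carbon changes how the alkene sits in the ligand pocket. Substitution may also leak to the α-carbon, or the hydroboration of the cross-conjugated diene may be incomplete or unselective. The fallback sets out from 22 and 13 and comes back at 26. It moves the acid to the alcohol oxidation level so that a Grignard reagent can be used, which is the nucleophile class with direct precedent on 2-methyl-substituted allylic chlorides. Reduction of 22 with i-Bu2AlH (CH2Cl2, −78 °C) gives (2Z)-2-ethenyl-5-(furan-3-yl)pent-2-en-1-ol F1, and silylation (TBSCl, imidazole) gives tert-butyl{[(2Z)-2-ethenyl-5-(furan-3-yl)pent-2-en-1-yl]oxy}dimethylsilane F2. Hydroboration of the vinyl group with 9-BBN and oxidation (NaOH, H2O2) gives (3Z)-3-{[(tert-butyldimethylsilyl)oxy]methyl}-6-(furan-3-yl)hex-3-en-1-ol F3, and CBr4/PPh3 gives {[(2Z)-2-(2-bromoethyl)-5-(furan-3-yl)pent-2-en-1-yl]oxy}(tert-butyl)dimethylsilane F4. Its Grignard reagent F5 (Mg, THF) is added slowly to 13 with CuTC (Cu(O2CC4H3S), monovalent copper) and a chiral phosphoramidite ligand in CH2Cl2 at −78 °C, an enantioselective SN2′ alkylation that should give tert-butyl({(2Z)-5-(furan-3-yl)-2-[(3R,5E,9Z)-6,10,14-trimethyl-3-(prop-1-en-2-yl)pentadeca-5,9,13-trien-1-yl]pent-2-en-1-yl}oxy)dimethylsilane F6. TBAF then gives (2Z)-5-(furan-3-yl)-2-[(3R,5E,9Z)-6,10,14-trimethyl-3-(prop-1-en-2-yl)pentadeca-5,9,13-trien-1-yl]pent-2-en-1-ol F7, MnO2 gives (2Z)-5-(furan-3-yl)-2-[(3R,5E,9Z)-6,10,14-trimethyl-3-(prop-1-en-2-yl)pentadeca-5,9,13-trien-1-yl]pent-2-enal F8, and Pinnick oxidation (NaClO2, NaH2PO4, 2-methylbut-2-ene, t-BuOH/H2O) gives 26, so that step 13 is not needed.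

Step 11. Tin-to-palladium transfer at the hindered, electron-poor α-carbon may be slow enough for protodestannylation to take over, and the ester-substituted diene may be lost by Diels–Alder self-dimerisation on concentration. The fallback sets out from 20 and comes back at 22, and reverses the polarity of the coupling. Iododestannylation of 20 (I2, CH2Cl2, 0 °C, retention) gives methyl (2E)-5-(furan-3-yl)-2-iodopent-2-enoate F9. Suzuki–Miyaura coupling of this iodide with potassium vinyltrifluoroborate (PdCl2(dppf), Cs2CO3, THF/H2O, 40 °C) should give 22, whose solution is filtered through silica and taken into step 12 without concentration to dryness.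

Step 5. Ionisation of the allylic acetate may be slow, so that methyl transfer from excess Me3Al or π–σ–π isomerisation of the allylpalladium intermediate (loss of the 2E geometry) competes. The fallback sets out from 6 and comes back at 12, and builds the C2–C3 alkene by olefination instead of allylation. Carboalumination of 6 to 10 as in step 5, conversion into the alanate with n-BuLi and opening of ethylene oxide gives (3E,7Z)-4,8,12-trimethyltrideca-3,7,11-trien-1-ol F10. Dess–Martin oxidation gives (3E,7Z)-4,8,12-trimethyltrideca-3,7,11-trienal F11, which is used at once in a Wittig reaction with the stabilised ylide ethyl 2-(triphenylphosphoranylidene)propanoate (CH2Cl2, rt) to give ethyl (2E,5E,9Z)-2,6,10,14-tetramethylpentadeca-2,5,9,13-tetraenoate F12. Reduction with i-Bu2AlH (−78 °C) gives 12, so that steps 3, 4 and 6 are not needed.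

Further compounds
F1 | step 12 | (2Z)-2-ethenyl-5-(furan-3-yl)pent-2-en-1-ol | C=C/C(CO)=C/CCc1ccoc1
F2 | step 12 | tert-butyl{[(2Z)-2-ethenyl-5-(furan-3-yl)pent-2-en-1-yl]oxy}dimethylsilane | C=C/C(CO[Si](C)(C)C(C)(C)C)=C/CCc1ccoc1
F3 | step 12 | (3Z)-3-{[(tert-butyldimethylsilyl)oxy]methyl}-6-(furan-3-yl)hex-3-en-1-ol | OCC/C(CO[Si](C)(C)C(C)(C)C)=C/CCc1ccoc1
F4 | step 12 | {[(2Z)-2-(2-bromoethyl)-5-(furan-3-yl)pent-2-en-1-yl]oxy}(tert-butyl)dimethylsilane | BrCC/C(CO[Si](C)(C)C(C)(C)C)=C/CCc1ccoc1
F5 | step 12 | Grignard reagent of F4, bromo{(3Z)-3-{[(tert-butyldimethylsilyl)oxy]methyl}-6-(furan-3-yl)hex-3-en-1-yl}magnesium | Br[Mg]CC/C(CO[Si](C)(C)C(C)(C)C)=C/CCc1ccoc1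
F6 | step 12 | tert-butyl({(2Z)-5-(furan-3-yl)-2-[(3R,5E,9Z)-6,10,14-trimethyl-3-(prop-1-en-2-yl)pentadeca-5,9,13-trien-1-yl]pent-2-en-1-yl}oxy)dimethylsilane | C=C(C)[C@@H](C/C=C(\C)CC/C=C(/C)CCC=C(C)C)CC/C(=C/CCc1ccoc1)CO[Si](C)(C)C(C)(C)C
F7 | step 12 | (2Z)-5-(furan-3-yl)-2-[(3R,5E,9Z)-6,10,14-trimethyl-3-(prop-1-en-2-yl)pentadeca-5,9,13-trien-1-yl]pent-2-en-1-ol | C=C(C)[C@@H](C/C=C(\C)CC/C=C(/C)CCC=C(C)C)CC/C(=C/CCc1ccoc1)CO
F8 | step 12 | (2Z)-5-(furan-3-yl)-2-[(3R,5E,9Z)-6,10,14-trimethyl-3-(prop-1-en-2-yl)pentadeca-5,9,13-trien-1-yl]pent-2-enal | C=C(C)[C@@H](C/C=C(\C)CC/C=C(/C)CCC=C(C)C)CC/C(=C/CCc1ccoc1)C=O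
F9 | step 11 | methyl (2E)-5-(furan-3-yl)-2-iodopent-2-enoate | COC(=O)/C(I)=C\CCc1ccoc1
F10 | step 5 | (3E,7Z)-4,8,12-trimethyltrideca-3,7,11-trien-1-ol | OCC/C=C(\C)CC/C=C(/C)CCC=C(C)C
F11 | step 5 | (3E,7Z)-4,8,12-trimethyltrideca-3,7,11-trienal | O=CC/C=C(\C)CC/C=C(/C)CCC=C(C)C
F12 | step 5 | ethyl (2E,5E,9Z)-2,6,10,14-tetramethylpentadeca-2,5,9,13-tetraenoate | CCOC(=O)/C(C)=C/C/C=C(\C)CC/C=C(/C)CCC=C(C)C
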